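| setting | teal | green | grey | amber | west | south-west | south-east | south |
|---|---|---|---|---|---|---|---|---|
| substrate | 0.031 M | 0.031 M | 0.031 M | 0.031 M | 0.031 M | 0.031 M (fed, over 1.25 d) | 0.031 M | 0.031 M |
| coupling partner | 0.0217 M | 0.0217 M | 0.0217 M | 0.033 M | 0.0217 M | 0.0217 M | 0.0217 M | 0.0217 M |
| free catalyst | 0.31 mM | 0.15 mM | 0.23 mM | 0.31 mM | 0.31 mM | 0.31 mM | 0.31 mM | 0.31 mM |
| remark | run made earlier | run made earlier | run made earlier | run made earlier | a closed flask charged with all of it at once and left for 2.5 d | a stirred flask in which substrate is dosed at a steady rate over 1.25 d without added volume, worked up at 2.5 d | a tube with plug flow, the mixed feed as stated, residence time 2.5 d | a single well-mixed tank run continuously and read at steady state, 2.5 d in it on average |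
| time |  |  |  |  | 2.5 d | 2.5 d | 2.5 d |  |

| run | time / h | product / % | substrate / % |
|---|---|---|---|
| teal | 6.00 | 12 | 86 |
| teal | 12.0 | 15 | 84 |
| teal | 20.0 | 17 | 82 |
| teal | 25.0 | 17 | 79 |
| teal | 30.0 | 18 | 81 |
| teal | 40.0 | 20 | 76 |
| green | 6.00 | 4 | 93 |
| green | 12.0 | 10 | 92 |
| green | 20.0 | 14 | 85 |
| green | 25.0 | 14 | 84 |
| green | 30.0 | 16 | 84 |
| green | 40.0 | 18 | 84 |
| grey | 6.00 | 8 | 90 |
| grey | 12.0 | 9 | 86 |
| grey | 20.0 | 12 | 85 |
| grey | 25.0 | 17 | 80 |
| grey | 30.0 | 16 | 81 |
| grey | 40.0 | 18 | 80 |
| amber | 8.00 | 16 | 82 |
| amber | 15.0 | 24 | 77 |
| amber | 20.0 | 25 | 72 |
| amber | 30.0 | 31 | 68 |
| amber | 40.0 | 34 | 65 |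

(standard deviation of a reading: 2 percentage points)

- the stated concentrations are those of everything mixed, before any reaction; amounts are the same in each set-up
- the numbers in the tables scatter by 2 percentage points (one standard deviation)
- the feed brings no volume worth counting
- the earlier runs were made in a closed, stirred flask

* the set-up with the highest amount of product at the outlet or at the end, in percent of the substrate put in ("none" if the first two lie within 2 percentage points) (west / south-west / south-east / south / none)
* amount of product at the outlet or at the end, in percent of the substrate put in, west
* amount of product at the outlet or at the end, in percent of the substrate put in, south-west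
* amount of product at the outlet or at the end, in percent of the substrate put in, south-east
* amount of product at the outlet or at the end, in percent of the substrate put in, south

The leftover strikes me first: at 40.0 h the teal run still holds 76% of its substrate beside 20% of product, and its curve has flattened, so I suspect the catalyst rather than the reagents. The bench rule for a catalyst that gives out is a fixed turnover number, product per catalyst charged, which teal puts at 20.0. The green run has about half of teal's catalyst, so the rule allows it 9.68%, but it reads 18%, well above that even with a scatter of 2 percentage points, and there the rule stops working. Turnovers per catalyst rise on dilution, to 37.2 in green, which I read as a loss that quickens when catalyst stands crowded.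

So I follow one catalyst molecule: at each round it comes to a fork, going on with the coupling partner or being lost. The amber and teal runs, read at the same 40.0 h, give me the yield order in partner, the power to which product at a fixed time rises with the charge of coupling partner: 1.27, a reading that carries the scatter. My own reckoning puts west and south-east equal, since a plug-flow tube repeats the closed flask's course, and somewhat above teal's last reading, since 2.5 d is longer than 40.0 h. I expect dosing, which holds the substrate low, and the tank, which holds its contents at the outlet's level, to lose nothing against them.

The forecast gives west 22%, south-east 22% and south 25%, and names south as best. I part from it on south-west, where it says 8% on the ground that “Dosing wastes the active early catalyst”.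

The flasks give west 23.2%, south-west 25.5%, south-east 23.2% and south 26.1%. South and south-west lie within 2 points of each other, so the answer for best is none.

    substrate + free catalyst → catalyst intermediate A (k = 8100 /M/h)
    coupling partner + catalyst intermediate A → catalyst intermediate B (k = 700 /M/h)
    catalyst intermediate B → catalyst intermediate C (k = 6.50 /h)
    catalyst intermediate C → free catalyst + product (k = 22.0 /h)
    2 catalyst intermediate A → spent catalyst (k = 11000 /M/h)

The lost branch of my fork is the pairing of catalyst intermediate A, and it is the main reason for the low yield of south-east: with that step struck out, south-east goes from 23.2% to 70.0%. The other branch of my fork is the step of the coupling partner with catalyst intermediate A, and for it I keep the yield order of 1.27, read from the runs at a fixed time. Carried to the same tube with 0.0087 M of coupling partner, that order scales south-east's 23.2% down to 7.29%; the computed result for that flask is 7.32%, with 92% of its substrate left.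

The earlier runs and the new flask are simulated with constants of no real substance; noise was put on by code.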